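# Total synthesis proposal for dichrostachine A

**Assumptions (one line each)**
- Terpenoid carbons use labdane numbering (C18 = 4α‑CH2O, C19 = 4β‑CH3, C20 = 10β‑CH3, C17 = exocyclic CH2); flavonoid carbons use flavone numbering (C2–C8a, C1′–C6′).
- The target SMILES is read as 4α‑CH2OH, 5α‑H, 7β‑OH, 9β‑side chain, 10β‑CH3, with new centres 12R, 1′S, 6′R; C11, the chromonyl group and H‑6′ are all cis on the new cyclohexene.
- The diene partner is the (12E)‑triene, so the target needs a chromone‑endo (quinone‑exo) Diels–Alder transition state.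
- Numbers are given to substrates, carbon‑donating building blocks, intermediates and the target; simple heteroatom reagents (TBSCl, O3, mCPBA, H2O) are given with SMILES but not numbered.
- The (S,S) catalyst antipode is taken as the one exposing the Re,Re face of C1′=C6′; if it proves to be the other, its enantiomer is used.

## Retrosynthetic overview
1. Target ⇒ global desilylation ⇒ [4+2] of labdatriene 22 (C12=C13–C14=C15) with flavone‑quinone 28 (C1′=C6′). This forms the cyclohexene ring (C12–C1′, C15–C6′) and sets C12, C1′, C6′; it is the proposed new catalytic step.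
2. Quinone 28 ⇐ CAN oxidation of a 2′,4′,5′‑trimethoxyflavone ⇐ chromone ring from phloroacetophenone + 2,4,5‑trimethoxybenzoyl chloride (acylation, cyclodehydration).
3. Diene 22 ⇐ C8 methylenation and Luche reduction of a 7‑ketone (C17, C7‑OH); (E)‑diene by HWE then Wittig; both carbonyls from ozonolysis of an allyl and an isopropenyl group (acetyl → Baeyer–Villiger → C7–O).
4. Decalin ⇐ reductive hydroxymethylation (sets C4, C5) and Wolff–Kishner of a Robinson enone (sets C10) ⇐ Sakurai allylation (sets C9) of (S)‑carvone.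
5. Ring order: ring B (carvone) → ring A (Robinson) → chromone pyranone ring (separate branch) → cyclohexene ring last (Diels–Alder); the enedione ring is the oxidised flavone B‑ring.

## Fragment A: labdatriene 22

**Step 1**
Reactants: 1 (S)‑(+)‑carvone; 2 allyltrimethylsilane
Product: 3 (2R,3S,5S)‑3‑allyl‑2‑methyl‑5‑isopropenylcyclohexanone (C2 epimer mixture is inconsequential)
Conditions: TiCl4, CH2Cl2, −78 °C; H2O
Reagents that add atoms: allyltrimethylsilane (2), C=CC[Si](C)(C)C
Why: Hosomi–Sakurai conjugate allylation; axial attack anti to the C5 isopropenyl gives the 3,5‑trans product, setting future C9.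

**Step 2**
Reactants: 3; 4 ethyl vinyl ketone
Product: 5 (4aR,5S,7S)‑5‑allyl‑1,4a‑dimethyl‑7‑isopropenyl‑4,4a,5,6,7,8‑hexahydronaphthalen‑2(3H)‑one (9β‑allyl, 7α‑isopropenyl, 10β‑CH3, Δ4‑3‑one)
Conditions: EVK, KOH (cat.), EtOH, −10 °C → rt; then NaOEt, EtOH, reflux
Reagents that add atoms: ethyl vinyl ketone (4), CCC(=O)C=C
Why: Robinson annulation; the more substituted enolate is alkylated axially, trans to the adjacent pseudo‑axial allyl group (as with 2,3‑dialkylcyclohexanones in eremophilane syntheses), setting C10 with 10β‑CH3.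

**Step 3**
Reactants: 5; 6 formaldehyde (monomer, cracked from paraformaldehyde)
Product: 7 9β‑allyl‑4α‑(hydroxymethyl)‑7α‑isopropenyl‑4β,10β‑dimethyl‑trans‑decalin‑3‑one (5α‑H)
Conditions: Li, NH3(l)/THF, t‑BuOH (1 equiv), −78 °C; isoprene; then CH2O(g), THF, −78 °C; NH4Cl
Reagents that add atoms: formaldehyde (6), C=O
Why: Stork reductive alkylation; axial protonation at C5 gives the trans‑decalin, and the regio‑defined enolate is hydroxymethylated from the α‑face anti to the axial 10β‑methyl, giving 4α‑CH2OH/4β‑CH3 (same outcome as C4 of aphidicolin); isolated alkenes are inert.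

**Step 4**
Reactants: 7
Product: 8 (9β‑allyl‑7α‑isopropenyl‑4β,10β‑dimethyl‑trans‑decalin‑4α‑yl)methanol
Conditions: N2H4·H2O, diethylene glycol, 130 °C (hydrazone first); then KOH, 200 °C, Ar
Reagents that add atoms: none
Why: Wolff–Kishner (Huang‑Minlon) reduction; pre‑forming the hydrazone before adding base suppresses retro‑aldol, the quaternary C4 prevents elimination, and no stereocentre is touched.

**Step 5**
Reactants: 8
Product: 9 TBS ether of 8 (18‑OTBS)
Conditions: TBSCl, imidazole, DMF, rt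
Reagents that add atoms: TBSCl, CC(C)(C)[Si](C)(C)Cl
Why: Standard silylation of the primary neopentyl alcohol.

**Step 6**
Reactants: 9
Product: 10 2‑[7α‑acetyl‑4α‑(TBSOCH2)‑4β,10β‑dimethyl‑trans‑decalin‑9β‑yl]acetaldehyde
Conditions: O3, CH2Cl2/MeOH, −78 °C; then Me2S
Reagents that add atoms: ozone, [O-][O+]=O
Why: Ozonolysis with reductive work‑up cleaves both alkenes (allyl → C12 aldehyde, isopropenyl → methyl ketone); the silyl ether is inert.

**Step 7**
Reactants: 10; 11 methyl 2‑(dimethoxyphosphoryl)propanoate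
Product: 12 methyl (E)‑4‑[7‑acetyl‑4α‑(TBSOCH2)‑4β,10β‑dimethyl‑trans‑decalin‑9β‑yl]‑2‑methylbut‑2‑enoate (drawn 7α; C7 epimerisation is inconsequential because C7 later becomes a ketone)
Conditions: LiCl, DBU, MeCN, 0 °C → rt
Reagents that add atoms: phosphonate (11), COC(=O)C(C)P(=O)(OC)OC
Why: Horner–Wadsworth–Emmons (Masamune–Roush) olefination; aldehyde‑selective over the methyl ketone and E‑selective for the trisubstituted enoate (C12=C13, C16).

**Step 8**
Reactants: 12
Product: 13 the corresponding 7‑acetate (methyl (E)‑4‑[7‑acetoxy‑…‑9β‑yl]‑2‑methylbut‑2‑enoate)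
Conditions: mCPBA, NaHCO3, CH2Cl2, rt → 35 °C
Reagents that add atoms: mCPBA, O=C(OO)c1cccc(Cl)c1
Why: Baeyer–Villiger oxidation; the secondary ring carbon migrates with retention, and the electron‑poor enoate is not epoxidised.

**Step 9**
Reactants: 13
Product: 14 18‑TBSO‑15,17‑dinorlabd‑12E‑ene‑7,14‑diol
Conditions: DIBAL‑H (excess), CH2Cl2, −78 → 0 °C; Rochelle salt
Reagents that add atoms: none
Why: DIBAL reduces the enoate 1,2 to the allylic alcohol and cleaves the acetate in the same operation.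

**Step 10**
Reactants: 14
Product: 15 18‑TBSO‑7‑oxo‑15,17‑dinorlabd‑12E‑en‑14‑al
Conditions: Dess–Martin periodinane, NaHCO3, CH2Cl2, rt
Reagents that add atoms: none
Why: Dess–Martin oxidation of both alcohols; neutral conditions keep the E‑enal geometry and the TBS ether.

**Step 11**
Reactants: 15; 16 methyltriphenylphosphonium bromide
Product: 17 18‑TBSO‑17‑norlabda‑12E,14‑dien‑7‑one
Conditions: 16, KHMDS, THF; add to 15 (1.05 equiv ylide), −78 → 0 °C
Reagents that add atoms: methyltriphenylphosphonium bromide (16), C[P+](c1ccccc1)(c1ccccc1)c1ccccc1.[Br-]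
Why: Wittig methylenation; the enal reacts far faster than the ring ketone at low temperature and the C12=C13 geometry is retained.

**Step 12**
Reactants: 17; 18 Eschenmoser's salt
Product: 19 17‑(dimethylamino)‑18‑TBSO‑labda‑12E,14‑dien‑7‑one (C8 epimers)
Conditions: LDA, THF, −78 °C; then Me2N+=CH2 I−, −78 °C → rt
Reagents that add atoms: Eschenmoser's salt (18), C=[N+](C)C.[I-]
Why: Kinetic enolate Mannich reaction; deprotonation occurs at C8 because the axial 6β‑H is shielded by the 4β‑ and 10β‑methyls (and Δ7 is also the thermodynamically preferred enolate).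

**Step 13**
Reactants: 19
Product: 20 18‑TBSO‑labda‑8(17),12E,14‑trien‑7‑one
Conditions: MeI, CH2Cl2, rt; then aq. NaHCO3, rt (used directly)
Reagents that add atoms: none (MeI only quaternises the amine, which is lost as Me3N)
Why: Quaternisation and mild β‑elimination give the α‑methylene ketone; weak base avoids isomerisation to the endocyclic enone.

**Step 14**
Reactants: 20
Product: 21 18‑TBSO‑labda‑8(17),12E,14‑trien‑7β‑ol
Conditions: NaBH4, CeCl3·7H2O, MeOH, −78 °C
Reagents that add atoms: none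
Why: Luche 1,2‑reduction; axial hydride delivery from the α‑face gives the equatorial 7β‑alcohol, setting C7.

**Step 15**
Reactants: 21
Product: 22 7β,18‑bis(TBSO)‑labda‑8(17),12E,14‑triene
Conditions: TBSOTf, 2,6‑lutidine, CH2Cl2, −78 → 0 °C
Reagents that add atoms: TBSOTf, CC(C)(C)[Si](C)(C)OS(=O)(=O)C(F)(F)F
Why: Standard silylation of a hindered secondary allylic alcohol under non‑acidic conditions.

## Fragment B: flavone‑quinone 28

**Step 16**
Reactants: 23 2′,4′,6′‑trihydroxyacetophenone; 24 2,4,5‑trimethoxybenzoyl chloride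
Product: 25 1‑(2,4,6‑trihydroxyphenyl)‑3‑(2,4,5‑trimethoxyphenyl)propane‑1,3‑dione
Conditions: LiHMDS (4.5 equiv), THF, −78 °C; then 24, −78 °C → rt; aq. HCl
Reagents that add atoms: acid chloride (24), COc1cc(OC)c(cc1OC)C(Cl)=O
Why: Baker–Venkataraman‑type C‑acylation of the lithium polyanion (Cushman protocol); the tri‑phenoxide enolate is acylated at carbon without phenol protection.

**Step 17**
Reactants: 25
Product: 26 5,7‑dihydroxy‑2′,4′,5′‑trimethoxyflavone
Conditions: H2SO4 (cat.), AcOH, 95 °C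
Reagents that add atoms: none
Why: Acid‑catalysed cyclodehydration of the o‑hydroxyaryl 1,3‑diketone forms the chromone ring.

**Step 18**
Reactants: 26
Product: 27 5,7‑bis(TBSO)‑2′,4′,5′‑trimethoxyflavone
Conditions: TBSOTf (2.5 equiv), Et3N, CH2Cl2, 0 °C → rt
Reagents that add atoms: TBSOTf, CC(C)(C)[Si](C)(C)OS(=O)(=O)C(F)(F)F
Why: Silylation of both phenols; the triflate is needed for the hydrogen‑bonded 5‑OH.

**Step 19**
Reactants: 27
Product: 28 2‑[5,7‑bis(TBSO)‑4‑oxo‑4H‑chromen‑2‑yl]‑5‑methoxy‑1,4‑benzoquinone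
Conditions: CAN (2.5 equiv), MeCN/H2O, 0 °C, 15 min
Reagents that add atoms: water, O (source of the quinone oxygens)
Why: CAN oxidative demethylation; the 1,2,4‑trimethoxyaryl ring is much easier to oxidise than the acyl‑deactivated A‑ring and gives the p‑quinone with the 4′‑OMe retained, while aryl TBS ethers survive the short cold exposure.

## Coupling and completion

**Step 20**
Reactants: 22; 28
Product: 29 5,7,7β‑terpenyl,18‑tetrakis‑O‑TBS dichrostachine A (12R,1′S,6′R; C11, chromonyl and H‑6′ cis)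
Conditions: (S,S)‑IDPi (BINOL‑derived N‑triflyl imidodiphosphorimidate, 10 mol %) pre‑silylated with 2‑methylallyl‑TBS (12 mol %); 22 (1.3 equiv), toluene/CH2Cl2, −60 °C; Et3N/MeOH quench
Reagents that add atoms: none (silyl group is only shuttled catalytically)
Why: Proposed new method: the chiral silylium ion pair silylates the most basic oxygen (chromone C4=O, far more basic than the quinone carbonyls) to give a 4‑siloxybenzopyrylium whose C2 oxocarbenium character makes C1′=C6′ a vinyl‑oxocarbenium dienophile with its largest LUMO coefficient at C6′, so the unsubstituted diene terminus C15 bonds to C6′ and C12 to C1′; the cationic pyrylium, not the quinone carbonyls, is then the endo‑directing group, which places the E‑diene's C11 cis to the chromonyl, and the confined counter‑anion paired near C2 blocks one face so the diene adds to the Re,Re face and sets C12, C1′ and C6′ regardless of the remote terpene centres. Closest known reaction types: Gassman cationic Diels–Alder of vinyl oxocarbenium ions, silylium/chiral‑counteranion Diels–Alder of enoates, and chiral‑anion‑controlled additions to 4‑siloxybenzopyrylium ions.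

**Step 21**
Reactants: 29
Product: 30 dichrostachine A
Conditions: HF·pyridine, pyridine/THF, 0 °C → rt
Reagents that add atoms: none
Why: Buffered fluoride desilylation removes the two aryl and two alkyl TBS ethers without base, so the cis ring fusion (C6′), the enedione and the allylic alcohol are not disturbed.

## Compound list

1 | (S)‑(+)‑carvone | CC1=CC[C@@H](CC1=O)C(C)=C | starting material
2 | allyltrimethylsilane | C=CC[Si](C)(C)C | starting material
3 | (2R,3S,5S)‑3‑allyl‑2‑methyl‑5‑isopropenylcyclohexanone | C1[C@H](C(C)=C)CC(=O)[C@H](C)[C@H]1CC=C | intermediate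
4 | ethyl vinyl ketone | CCC(=O)C=C | starting material
5 | (4aR,5S,7S)‑5‑allyl‑1,4a‑dimethyl‑7‑isopropenyl‑4,4a,5,6,7,8‑hexahydronaphthalen‑2(3H)‑one | C1[C@H](C(C)=C)CC2=C(C)C(=O)CC[C@]2(C)[C@H]1CC=C | intermediate
6 | formaldehyde | C=O | starting material
7 | 9β‑allyl‑4α‑(hydroxymethyl)‑7α‑isopropenyl‑4β,10β‑dimethyl‑trans‑decalin‑3‑one | C1[C@H](C(C)=C)C[C@H]2[C@](C)(CO)C(=O)CC[C@]2(C)[C@H]1CC=C | intermediate
8 | (9β‑allyl‑7α‑isopropenyl‑4β,10β‑dimethyl‑trans‑decalin‑4α‑yl)methanol | C1[C@H](C(C)=C)C[C@H]2[C@](C)(CO)CCC[C@]2(C)[C@H]1CC=C | intermediate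
9 | TBS ether of 8 | C1[C@H](C(C)=C)C[C@H]2[C@](C)(CO[Si](C)(C)C(C)(C)C)CCC[C@]2(C)[C@H]1CC=C | intermediate
10 | 2‑[7α‑acetyl‑4α‑(TBSOCH2)‑4β,10β‑dimethyl‑trans‑decalin‑9β‑yl]acetaldehyde | C1[C@H](C(C)=O)C[C@H]2[C@](C)(CO[Si](C)(C)C(C)(C)C)CCC[C@]2(C)[C@H]1CC=O | intermediate
11 | methyl 2‑(dimethoxyphosphoryl)propanoate | COC(=O)C(C)P(=O)(OC)OC | starting material
12 | methyl (E)‑4‑[7α‑acetyl‑4α‑(TBSOCH2)‑4β,10β‑dimethyl‑trans‑decalin‑9β‑yl]‑2‑methylbut‑2‑enoate | C1[C@H](C(C)=O)C[C@H]2[C@](C)(CO[Si](C)(C)C(C)(C)C)CCC[C@]2(C)[C@H]1C/C=C(\C)C(=O)OC | intermediate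
13 | methyl (E)‑4‑[7α‑acetoxy‑4α‑(TBSOCH2)‑4β,10β‑dimethyl‑trans‑decalin‑9β‑yl]‑2‑methylbut‑2‑enoate | C1[C@H](OC(C)=O)C[C@H]2[C@](C)(CO[Si](C)(C)C(C)(C)C)CCC[C@]2(C)[C@H]1C/C=C(\C)C(=O)OC | intermediate
14 | 18‑TBSO‑15,17‑dinorlabd‑12E‑ene‑7α,14‑diol | C1[C@H](O)C[C@H]2[C@](C)(CO[Si](C)(C)C(C)(C)C)CCC[C@]2(C)[C@H]1C/C=C(\C)CO | intermediate
15 | 18‑TBSO‑7‑oxo‑15,17‑dinorlabd‑12E‑en‑14‑al | C1C(=O)C[C@H]2[C@](C)(CO[Si](C)(C)C(C)(C)C)CCC[C@]2(C)[C@H]1C/C=C(\C)C=O | intermediate
16 | methyltriphenylphosphonium bromide | C[P+](c1ccccc1)(c1ccccc1)c1ccccc1.[Br-] | starting material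
17 | 18‑TBSO‑17‑norlabda‑12E,14‑dien‑7‑one | C1C(=O)C[C@H]2[C@](C)(CO[Si](C)(C)C(C)(C)C)CCC[C@]2(C)[C@H]1C/C=C(\C)C=C | intermediate
18 | Eschenmoser's salt | C=[N+](C)C.[I-] | starting material
19 | 17‑(dimethylamino)‑18‑TBSO‑labda‑12E,14‑dien‑7‑one (C8 epimers) | CN(C)CC1C(=O)C[C@H]2[C@](C)(CO[Si](C)(C)C(C)(C)C)CCC[C@]2(C)[C@H]1C/C=C(\C)C=C | intermediate
20 | 18‑TBSO‑labda‑8(17),12E,14‑trien‑7‑one | C=C1C(=O)C[C@H]2[C@](C)(CO[Si](C)(C)C(C)(C)C)CCC[C@]2(C)[C@H]1C/C=C(\C)C=C | intermediate
21 | 18‑TBSO‑labda‑8(17),12E,14‑trien‑7β‑ol | C=C1[C@@H](O)C[C@H]2[C@](C)(CO[Si](C)(C)C(C)(C)C)CCC[C@]2(C)[C@H]1C/C=C(\C)C=C | intermediate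
22 | 7β,18‑bis(TBSO)‑labda‑8(17),12E,14‑triene | C=C1[C@@H](O[Si](C)(C)C(C)(C)C)C[C@H]2[C@](C)(CO[Si](C)(C)C(C)(C)C)CCC[C@]2(C)[C@H]1C/C=C(\C)C=C | intermediate
23 | 2′,4′,6′‑trihydroxyacetophenone | CC(=O)c1c(O)cc(O)cc1O | starting material
24 | 2,4,5‑trimethoxybenzoyl chloride | COc1cc(OC)c(cc1OC)C(Cl)=O | starting material
25 | 1‑(2,4,6‑trihydroxyphenyl)‑3‑(2,4,5‑trimethoxyphenyl)propane‑1,3‑dione | COc1cc(OC)c(cc1OC)C(=O)CC(=O)c1c(O)cc(O)cc1O | intermediate
26 | 5,7‑dihydroxy‑2′,4′,5′‑trimethoxyflavone | COc1cc(OC)c(cc1OC)-c1cc(=O)c2c(O)cc(O)cc2o1 | intermediate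
27 | 5,7‑bis(TBSO)‑2′,4′,5′‑trimethoxyflavone | COc1cc(OC)c(cc1OC)-c1cc(=O)c2c(O[Si](C)(C)C(C)(C)C)cc(O[Si](C)(C)C(C)(C)C)cc2o1 | intermediate
28 | 2‑[5,7‑bis(TBSO)‑4‑oxo‑4H‑chromen‑2‑yl]‑5‑methoxy‑1,4‑benzoquinone | COC1=CC(=O)C(=CC1=O)c1cc(=O)c2c(O[Si](C)(C)C(C)(C)C)cc(O[Si](C)(C)C(C)(C)C)cc2o1 | intermediate
29 | tetra‑O‑TBS dichrostachine A | C=C1[C@@H](O[Si](C)(C)C(C)(C)C)C[C@H]2[C@](C)(CO[Si](C)(C)C(C)(C)C)CCC[C@]2(C)[C@H]1C[C@@H]1C(C)=CC[C@H]2C(=O)C(OC)=CC(=O)[C@@]12c1cc(=O)c2c(O[Si](C)(C)C(C)(C)C)cc(O[Si](C)(C)C(C)(C)C)cc2o1 | intermediate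
30 | dichrostachine A | C=C1[C@@H](O)C[C@H]2[C@](C)(CO)CCC[C@]2(C)[C@H]1C[C@@H]1C(C)=CC[C@H]2C(=O)C(OC)=CC(=O)[C@@]12c1cc(=O)c2c(O)cc(O)cc2o1 | target

## Summary

- **Total steps:** 21
- **Longest linear sequence:** 17 (steps 1–15, 20, 21)

**Three steps most likely to fail, with fallbacks**

1. **Step 20 (proposed chromone‑endo, counter‑anion‑controlled Diels–Alder).** Risks are competing quinone‑endo addition, poor face control and acid sensitivity of the diene. Fallback (known chemistry): run the uncatalysed biomimetic quinone Diels–Alder of 22 with 28 (toluene, 60–80 °C, or 10–15 kbar), accept substrate control, and isolate the required adduct from the regio‑/stereoisomers by preparative HPLC. If the chromonyl‑cis isomer is minor, switch to the (12Z)‑diene (Still–Gennari olefination in step 7), whose ordinary quinone‑endo adduct has the same relative configuration.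

2. **Step 4 (Wolff–Kishner on a β‑ketol).** The risk is retro‑aldol loss of the new C18 carbon. Fallback: change from anionic to radical deoxygenation — TBS‑protect 7, reduce the ketone with NaBH4, form the xanthate (NaH, CS2, MeI) and treat with Bu3SnH/AIBN (Barton–McCombie), which delivers 9 directly.

3. **Step 12 (regioselective C8 Mannich methylenation; affects steps 13–14).** The risk is C6 versus C8 enolisation and isomerisation of the exocyclic enone. Fallback: use the thermodynamic Δ7 TMS enol ether (TMSOTf, Et3N), a Lewis‑acid Mukaiyama aldol with aqueous formaldehyde (Yb(OTf)3), then MsCl/Et3N dehydration to 20. If the Luche reduction gives mainly 7α‑OH, invert by Mitsunobu esterification and hydrolysis.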